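The amber run, which has more catalyst than the others, reads its highest isomer of the product B at 0.833 d, at 52.4 % of the charge. Later, ochre and amber both read 47.9 % at 2.08 d. So I treat the rise as pseudo-first-order, with a rate that follows the catalyst, and the later fall as indifferent to it. The quantity I carry is the peak dose, catalyst concentration times the time of the peak of isomer of the product B: the catalyst-time at which the rise hands over to the fall.

| flask | substrate | catalyst | remark | time |
|---|---|---|---|---|
| ochre | 2 M | 280 mM | run made earlier |  |
| amber | 2 M | 440 mM | run made earlier |  |
| grey | 3 M | 200 mM | run made earlier |  |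
| flask | 2.0 M | 200 mM |  | 15 d |

- ochre (time / d: isomer of the product B / %, target / %): 0.417: 41.5, 24.1; 0.833: 48.5, 18.5; 2.08: 47.9, 14.9; 4.00: 44.3, 13.2; 10.0: 43.2, 12.0
- amber (time / d: isomer of the product B / %, target / %): 0.417: 49.7, 20.6; 0.833: 52.4, 16.1; 2.08: 47.9, 14.4; 4.00: 44.8, 13.3; 10.0: 42.9, 11.5
- grey (time / d: isomer of the product B / %, target / %): 0.417: 33.8, 27.7; 0.833: 43.2, 19.6; 2.08: 46.1, 15.7; 4.00: 44.7, 12.9; 10.0: 44.0, 12.5

(standard deviation of a reading: 0.5 percentage points)

- the best time, 15 d at the latest, for isomer of the product B
- the amount of isomer of the product B, in percent of the substrate charged, at that time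
- earliest time at which at least nineteen twentieths of that best amount are there, in d
- latest time at which they still are, in d

Amber gives the dose, and the flask's catalyst turns it into a time:

dose = 0.367 M·d, peak time = 1.83 d

The fall comes from ochre and amber averaged. Above their last readings, at 43.0 %, the excess shrinks between 2.08 d and 4.00 d:

excess 4.8 percentage points, then 1.5 points, half-life 1.13 d

Amber's peak reading stands 1 point under this curve. I take the same gap for the flask:

best = 47.6 %, threshold = 45.3 %, shut = 3.36 d

The weak link is the dose, taken from a single coarse reading. Ochre's two top readings nearly tie, so I put its peak midway between them on a log scale, and that independent run gives 0.369 M·d. The dose stands.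

The forecast says 1.6 d, 47 %, 0.85 d and 3.9 d, adding that “The shallow tail makes the shut time uncertain”, and its peak comes earlier than mine.

The flask peaks at 1.59 d with 47.7 %, and holds the share asked for from 0.910 d to 3.65 d.

substrate ⇌ dormant form (K = 0.231, k = 1.73 × 10⁻⁴ min⁻¹); substrate ⇌ target (K = 0.784, k = 0.00485 min⁻¹); isomer of the product A ⇌ isomer of the product B (K = 1.75, k = 2.85 × 10⁻⁴ min⁻¹); target ⇌ isomer of the product A (K = 2.02, k = 1.45 × 10⁻⁵ min⁻¹); isomer of the product B + catalyst ⇌ substrate + catalyst, rate k5*[catalyst]*[isomer of the product B] forward; the back reaction follows from the equilibrium constant (k = 0.00296 M⁻¹ min⁻¹) Its peak dose is therefore 0.318 M·d, lower than the dose I read from amber. At 1.59 d the flask holds 11.6 % isomer of the product A, yet the path from target to it makes no difference to the best. On the neighbouring flask with 0.50 M catalyst, this dose puts the peak near 0.636 d, earlier than in the flask, and that neighbour's best is 52.5 %.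

(The runs were computed for substances that don't exist, and the scatter is random.)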